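A leftover comes first: at 120 h cedar, the very flask asked about, still holds 29% of its substrate beside 30% target, so you should ask what ran short.

| setting | cedar | ash | flask |
|---|---|---|---|
| substrate | 0.30 M | 0.60 M | 0.30 M |
| reagent in the second phase | 0.315 M | 0.315 M | 0.315 M |
| temperature | 25 °C | 10 °C | 25 °C |
| remark | the very flask that is asked about, followed so far | run made earlier |  |
| time |  |  | 8.0 d |
| volume of the second phase over the first |  |  | 1.0 |

| run | time / h | target / % | substrate / % |
|---|---|---|---|
| cedar | 6.00 | 9 | 91 |
| cedar | 20.0 | 14 | 73 |
| cedar | 30.0 | 21 | 64 |
| cedar | 50.0 | 30 | 49 |
| cedar | 72.0 | 31 | 35 |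
| cedar | 96.0 | 33 | 34 |
| cedar | 120 | 30 | 29 |
| ash | 6.00 | 5 | 92 |
| ash | 12.0 | 8 | 94 |
| ash | 20.0 | 12 | 87 |
| ash | 25.0 | 16 | 79 |
| ash | 30.0 | 18 | 82 |
| ash | 40.0 | 23 | 76 |

(each reading ± 2 percentage points)

- beta: at 8.0 d add substrate, 50.0% of the amount charged, then wait 8.0 d
- theta: change nothing and wait 8.0 d more
- alpha: at 8.0 d raise the temperature by 10 K, then wait 8.0 d

* target, in percent of the substrate first charged, at 8.0 d
* the option that brings most further target ("none" if no option brings more than 2 percentage points) (beta / theta / alpha / none)
* target present, in percent of the substrate first charged, after beta
* target present, in percent of the substrate first charged, after alpha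

- in the second phase: reagent in the second phase; everything else is in the first
- charges count per volume of the first phase; a concentration in a rate is the amount of a species over the volume of its own phase; every rate counts per litre of the first phase
- additions leave the volume as it is
- the earlier runs were read with a standard deviation of 2 percentage points
- the earlier runs hold the two phases in the same ratio of volumes as the flask asked about
- a reading or a percentage of target counts all its forms, free or not

Substrate in the first phase takes reagent that comes over from the second phase and becomes target. Freeze a sum that cannot change, the reagent in whatever form: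

budget = c reagent in the second phase / c substrate = 1.05

That reagent budget, reagent charged per substrate charged, is my yardstick, and I take reagent as the limiting reagent.

Now climb the ladder in cedar. On the fastest rung target goes flat: 30% at 50.0 h, 33% at 96.0 h. On the next rung substrate slows later, from 49% to 34% over those same times. On the slowest rung the budget fills. Suppose each substrate lost took one reagent and the unread gap took one more:

at 120 h: 71.0% + 41.0% = 112%, against a budget of 105%

The sum stands above the budget, so apart from scatter, part of the gap may have cost no reagent.

My reckoning is that target holds at the mean of the readings from 50.0 h on, 31.0%, and that waiting and adding substrate bring little. The budget says nothing about heating a reagent-free form, so I leave alpha open.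

The forecast gives 31%, best none, 31.5% after beta and 31% after alpha: “Waiting, heating or adding substrate therefore gives almost no further target.”

The flask gives target, crystals counted in, of 32.4%, and best alpha: 42.4% after alpha, 33.9% after beta.

    crystals ⇌ target, rate k1*(cs1 - [target]) while solid is left; crystals form when [target] > cs1 (solubility = 43.0 mM, k = 18.0 h⁻¹)
    reagent in the reaction phase ⇌ reagent in the second phase, rate k2*([reagent in the reaction phase] - [reagent in the second phase]/K2) per volume of the first phase (partition coefficient = 2.30, kL = 0.0420 h⁻¹)
    target ⇌ isomer of the product (K = 1.50, k = 0.0310 h⁻¹, Ea = 92.0 kJ mol⁻¹, ΔH = −49.0 kJ mol⁻¹)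
    reagent in the reaction phase + target → over-reacted product (k = 30.0 M⁻¹ h⁻¹, Ea = 68.0 kJ mol⁻¹)
    substrate + reagent in the reaction phase → target (k = 25.0 M⁻¹ h⁻¹, Ea = 63.0 kJ mol⁻¹)
    (constants at 25 °C)

At 192 h the flask has paid 102% of substrate charged, counting substrate lost plus over-reacted product. Reagent in both phases holds 3.29% more, which closes on the budget of 105%. Alpha's gain of 10 percentage points is more than that remainder, while the isomer of the product holds 21.0%, and its step back to target takes no reagent in the scheme. The neighbour flask with 0.12 M substrate has a budget of 2.62, above the 2 that full over-reaction takes. It ends with substrate 0%, target 0.0463% and over-reacted product 98.4%.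

The readings are simulated for substances that don't exist; noise was put on by code.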